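**Retrosynthetic overview**
1. The naphthazarin is disconnected across the unsubstituted ring: target 10 ⇒ chiral 2‑substituted p‑benzoquinone 8 + 2,5‑bis(trimethylsilyloxy)furan 9 (Diels–Alder, bridge opening, double enolisation). The 2‑ and 6‑substituted naphthazarin tautomers are the same compound, so no phenol protecting groups are needed at the end.
2. Quinone 8 ⇒ oxidative dearomatisation (CAN) of the 2,5‑dimethoxyphenyl ester 7.
3. Ester 7 ⇒ Steglich acylation of (S)‑alcohol 5 with 3‑methylbut‑2‑enoic acid.
4. Alcohol 5 ⇒ cross‑metathesis of (S)‑homoallylic alcohol 3 with 2‑methyl‑2‑butene; 3 ⇒ Brown allylation of 2,5‑dimethoxybenzaldehyde, which sets the only stereocentre.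
5. Ring order: the first six‑membered ring comes from the benzaldehyde feedstock; the second is formed in the last step by the [4+2] annulation.

Assumption: the SMILES stereocentre is (S) (alkannin series), and furan 9 is a catalogue reagent (otherwise one step from succinic anhydride with TMSCl/Et3N/ZnCl2).

**Step 1**
Reactants: 1, 2,5‑dimethoxybenzaldehyde; 2, allylmagnesium bromide
Product: 3, (S)‑1‑(2,5‑dimethoxyphenyl)but‑3‑en‑1‑ol
Conditions: (−)‑Ipc2BOMe, allylMgBr, Et2O, 0 °C → rt; then 1, −78 °C; NaOH, H2O2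
Reagents that add atoms: allylmagnesium bromide, C=CC[Mg]Br
Why: Brown asymmetric allylboration, in which the (−)‑Ipc2B‑allyl reagent (from (+)‑α‑pinene) delivers allyl to the si face of the aryl aldehyde through a chair transition state to give the (S)‑carbinol (as with benzaldehyde, typically ≥94% ee).

**Step 2**
Reactants: 3, (S)‑1‑(2,5‑dimethoxyphenyl)but‑3‑en‑1‑ol; 4, 2‑methyl‑2‑butene
Product: 5, (S)‑1‑(2,5‑dimethoxyphenyl)‑4‑methylpent‑3‑en‑1‑ol
Conditions: Grubbs II (3–5 mol %), 2‑methyl‑2‑butene (large excess)/CH2Cl2, 35–40 °C, sealed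
Reagents that add atoms: 2‑methyl‑2‑butene, CC=C(C)C
Why: Olefin cross‑metathesis of a terminal alkene with excess 2‑methyl‑2‑butene installs the =CMe2 terminus (free alcohol tolerated) without touching the stereocentre.

**Step 3**
Reactants: 5, (S)‑1‑(2,5‑dimethoxyphenyl)‑4‑methylpent‑3‑en‑1‑ol; 6, 3‑methylbut‑2‑enoic acid
Product: 7, (S)‑1‑(2,5‑dimethoxyphenyl)‑4‑methylpent‑3‑en‑1‑yl 3‑methylbut‑2‑enoate
Conditions: DCC, DMAP (cat.), CH2Cl2, 0 °C → rt
Reagents that add atoms: 3‑methylbut‑2‑enoic acid, CC(C)=CC(=O)O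
Why: Steglich esterification acylates the alcohol oxygen under neutral conditions, so the C–O bond at the stereocentre is never broken (retention) and the electron‑rich benzylic position is not ionised.

**Step 4**
Reactants: 7, (S)‑1‑(2,5‑dimethoxyphenyl)‑4‑methylpent‑3‑en‑1‑yl 3‑methylbut‑2‑enoate
Product: 8, (S)‑1‑(3,6‑dioxocyclohexa‑1,4‑dien‑1‑yl)‑4‑methylpent‑3‑en‑1‑yl 3‑methylbut‑2‑enoate
Conditions: CAN (2.5–3 equiv), MeCN/H2O, 0 °C, 15 min (7 added to the CAN solution); used crude, kept dark
Reagents that add atoms: water, O (the quinone oxygens come from water; both OMe groups leave as MeOH)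
Why: Ce(IV) oxidative demethylation of a 1,4‑dimethoxyarene dearomatises the ring to the p‑quinone faster than it attacks the trisubstituted alkene or the esters, and inverse addition suppresses biaryl diquinone formation.

**Step 5**
Reactants: 8, the quinone from Step 4; 9, 2,5‑bis(trimethylsilyloxy)furan
Product: 10, alkannin β,β‑dimethylacrylate, i.e. (S)‑1‑(5,8‑dihydroxy‑1,4‑dioxo‑1,4‑dihydronaphthalen‑2‑yl)‑4‑methylpent‑3‑en‑1‑yl 3‑methylbut‑2‑enoate
Conditions: 9 (1.05–1.1 equiv), CH2Cl2, −78 → 0 °C, N2, dark; then 0.5 M HCl/THF, 0 °C → rt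
Reagents that add atoms: 2,5‑bis(trimethylsilyloxy)furan, C[Si](C)(C)Oc1ccc(O[Si](C)(C)C)o1 (supplies four carbons and two oxygens; silyl groups and the ring oxygen are lost)
Why: Diels–Alder reaction of the symmetric, electron‑rich bis(silyloxy)furan (the reaction type that converts p‑benzoquinone into naphthazarin) at the unsubstituted, more dienophilic C=C of 8 gives an oxa‑bridged bis‑silyl ketal that on mild acid opens to the 4a,8a‑dihydro‑1,4,5,8‑tetraone and doubly enolises to the naphthazarin, with the side‑chain stereocentre a spectator.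

**Compound list**
1 | 2,5‑dimethoxybenzaldehyde | COc1ccc(OC)c(C=O)c1 | starting material
2 | allylmagnesium bromide | C=CC[Mg]Br | starting material
3 | (S)‑1‑(2,5‑dimethoxyphenyl)but‑3‑en‑1‑ol | C=CC[C@H](O)c1cc(OC)ccc1OC | intermediate
4 | 2‑methyl‑2‑butene | CC=C(C)C | starting material
5 | (S)‑1‑(2,5‑dimethoxyphenyl)‑4‑methylpent‑3‑en‑1‑ol | CC(C)=CC[C@H](O)c1cc(OC)ccc1OC | intermediate
6 | 3‑methylbut‑2‑enoic acid | CC(C)=CC(=O)O | starting material
7 | (S)‑1‑(2,5‑dimethoxyphenyl)‑4‑methylpent‑3‑en‑1‑yl 3‑methylbut‑2‑enoate | CC(C)=CC[C@H](OC(=O)C=C(C)C)c1cc(OC)ccc1OC | intermediate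
8 | (S)‑1‑(3,6‑dioxocyclohexa‑1,4‑dien‑1‑yl)‑4‑methylpent‑3‑en‑1‑yl 3‑methylbut‑2‑enoate | CC(C)=CC[C@H](OC(=O)C=C(C)C)C1=CC(=O)C=CC1=O | intermediate
9 | 2,5‑bis(trimethylsilyloxy)furan | C[Si](C)(C)Oc1ccc(O[Si](C)(C)C)o1 | starting material
10 | alkannin β,β‑dimethylacrylate | CC(C)=CC[C@H](OC(=O)C=C(C)C)C1=CC(=O)c2c(O)ccc(O)c2C1=O | target

**Total steps:** 5. **Longest linear sequence:** 5.

**Steps most likely to fail, with fallbacks**
1. Step 5 (annulation). Risks are Mukaiyama–Michael or redox pathways instead of [4+2], and a second annulation on the product. Fallback: abandon late ring construction. Run the same allylation, metathesis and esterification on 1,4,5,8‑tetramethoxynaphthalene‑2‑carbaldehyde, then unveil the naphthazarin by two‑stage oxidative demethylation (CAN, then AgO/HNO3 followed by Na2S2O4).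
2. Step 4 (CAN oxidation). Risks are radical‑cation dimerisation to a biaryl diquinone or loss of the benzylic ester. Fallback: change the phenol protection. Start from 2,5‑dihydroxybenzaldehyde as its bis‑TBS ether and release the quinone by oxidative desilylation (PhI(OAc)2 or PCC), avoiding Ce(IV).
3. Step 2 (cross‑metathesis). Risks are incomplete conversion to the trisubstituted alkene or Ru–H isomerisation of the homoallylic alcohol. Fallback: make 5 by asymmetric ketone reduction instead. Add 2,5‑dimethoxyphenyllithium to N‑methoxy‑N,4‑dimethylpent‑3‑enamide to give the aryl ketone, then reduce with (−)‑DIP‑Cl (the enantiomer that gives (S)‑1‑arylalkanols).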